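**Retrosynthetic overview**
1. Target ⇐ lipase-mediated removal of a primary acetate from the side chain ⇐ Yamaguchi acylation of the C8 alcohol of the macrocycle with (2E)-4-acetoxy-2-methylbut-2-enoic acid (Wittig-derived).
2. Exocyclic methylene (C13) ⇐ Eschenmoser methylenation of the saturated cis-lactone; ten-membered ring ⇐ ring-closing metathesis forming the (Z)-C1=C10 alkene.
3. C8–C9 ⇐ catalyst-controlled methallylboration of a lactone aldehyde; C6–C7 (both stereocentres) ⇐ D-proline anti cross-aldol of a cis-epoxy aldehyde with methyl 4-oxobutanoate, the adduct lactonising on O6.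
4. Epoxy aldehyde ⇐ catalytic Sharpless epoxidation of (2Z)-3-methylhepta-2,6-dien-1-ol ⇐ hex-1-en-5-yne (acylation, syn-carbocupration, reduction).
5. Ring order: oxirane, then γ-lactone, then ten-membered carbocycle.

Assumption: the SMILES is read literally, i.e. (4R,5S,6S,7S,8R) with a (Z)-C1=C10 alkene, which means a cis-fused lactone and a cis-epoxide; germacrane locants are used (lactone carbonyl C12, C11, exocyclic C13, ring C1–C10, methyls on C4 and C10).

**Route**

Step 1
Reactants: 1 hex-1-en-5-yne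
Product: 3 methyl hept-6-en-2-ynoate, via lithium acetylide 2 (not isolated)
Conditions: n-BuLi, THF, −78 °C; then ClCO2Me, −78 → 0 °C
Reagents that add atoms: methyl chloroformate, COC(=O)Cl
Why: Deprotonation of the terminal alkyne and C-acylation of the acetylide with the chloroformate gives the ynoate needed for a stereodefined carbocupration, and no stereocentre is formed.

Step 2
Reactants: 3 methyl hept-6-en-2-ynoate
Product: 5 methyl (2Z)-3-methylhepta-2,6-dienoate, via vinylcuprate adduct 4 (not isolated)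
Conditions: Me2CuLi (from CuI and 2 MeLi), THF, −78 °C; aq. NH4Cl at −78 °C
Reagents that add atoms: lithium dimethylcuprate, [Li+].C[Cu-]C
Why: Syn carbocupration (cuprate conjugate addition) of the ynoate and protonation of the vinylcopper with retention place the butenyl chain cis to the ester, fixing the (Z)-trisubstituted alkene that becomes the cis-epoxide.

Step 3
Reactants: 5 methyl (2Z)-3-methylhepta-2,6-dienoate
Product: 7 (2Z)-3-methylhepta-2,6-dien-1-ol, via (2Z)-3-methylhepta-2,6-dienal 6 (not isolated)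
Conditions: iBu2AlH (2.5 equiv), CH2Cl2, −78 → 0 °C; aq. sodium potassium tartrate
Reagents that add atoms: none
Why: 1,2-Reduction of the enoate by the aluminium hydride (ester to allylic alcohol through the aldehyde) leaves the alkene geometry and the terminal vinyl group untouched.

Step 4
Reactants: 7 (2Z)-3-methylhepta-2,6-dien-1-ol
Product: 8 [(2S,3R)-3-(but-3-en-1-yl)-3-methyloxiran-2-yl]methanol
Conditions: Ti(OiPr)4 (10 mol %), L-(+)-diethyl tartrate (12 mol %), t-BuOOH, 4 Å MS, CH2Cl2, −20 °C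
Reagents that add atoms: tert-butyl hydroperoxide, CC(C)(C)OO
Why: Catalytic Sharpless asymmetric epoxidation is directed by the allylic hydroxyl, so only the 2,3-alkene reacts, and with the L-(+)-tartrate the oxygen is delivered to the face that gives the (2S,3R) cis-epoxide, i.e. C5 (S) and C4 (R), the first stereocentres of the route.

Step 5
Reactants: 8 [(2S,3R)-3-(but-3-en-1-yl)-3-methyloxiran-2-yl]methanol
Product: 9 (2R,3R)-3-(but-3-en-1-yl)-3-methyloxirane-2-carbaldehyde
Conditions: TEMPO (10 mol %), PhI(OAc)2, CH2Cl2, 23 °C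
Reagents that add atoms: none
Why: Oxoammonium-mediated (TEMPO) alcohol oxidation stops at the aldehyde without base, so the epoxide and its stereocentres are untouched (the label at C2 changes from S to R only because CHO now outranks C3).

Step 6
Reactants: 9 (2R,3R)-3-(but-3-en-1-yl)-3-methyloxirane-2-carbaldehyde + 10 methyl 4-oxobutanoate
Product: 12 (2S,3R)-2-[(2S,3R)-3-(but-3-en-1-yl)-3-methyloxiran-2-yl]-5-oxooxolane-3-carbaldehyde, via anti-aldol hydroxy ester 11 (not isolated)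
Conditions: D-proline (20 mol %), DMF, 4 °C, slow addition of 10; then PPTS (10 mol %), 4 Å MS, CH2Cl2, 23 °C
Reagents that add atoms: none
Why: In this enamine-catalysed cross-aldol (Houk–List transition state) the E-enamine of 10 attacks the Si face of the non-enolisable epoxy aldehyde, which is also its Felkin–Anh face (matched case), giving the anti aldol that sets C6 (S) and C7, and mild acid then lactonises the γ-hydroxy ester on O6 to the cis-fused lactone before any hydroxyl exists at C8.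

Step 7
Reactants: 12 (2S,3R)-2-[(2S,3R)-3-(but-3-en-1-yl)-3-methyloxiran-2-yl]-5-oxooxolane-3-carbaldehyde + 13 4,4,5,5-tetramethyl-2-(2-methylprop-2-en-1-yl)-1,3,2-dioxaborolane
Product: 15 (4S,5S)-5-[(2S,3R)-3-(but-3-en-1-yl)-3-methyloxiran-2-yl]-4-[(1R)-1-hydroxy-3-methylbut-3-en-1-yl]oxolan-2-one, via pinacol borate ester 14 (not isolated)
Conditions: (R)-TRIP phosphoric acid (5 mol %), 4 Å MS, toluene, −30 °C; aq. NaHCO3 work-up
Reagents that add atoms: none
Why: Chiral phosphoric acid-catalysed allylboration through a closed chair transition state delivers the methallyl group to the Re face of the aldehyde, the face also preferred by Felkin–Anh control from C7 (C6 anti to the nucleophile), which sets C8 (R) without Lewis acids or metal alkoxides that would endanger the epoxide or cause translactonisation.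

Step 8
Reactants: 15 (4S,5S)-5-[(2S,3R)-3-(but-3-en-1-yl)-3-methyloxiran-2-yl]-4-[(1R)-1-hydroxy-3-methylbut-3-en-1-yl]oxolan-2-one
Product: 16 (4R,5S)-5-[(2S,3R)-3-(but-3-en-1-yl)-3-methyloxiran-2-yl]-4-{(1R)-3-methyl-1-[(triethylsilyl)oxy]but-3-en-1-yl}oxolan-2-one
Conditions: Et3SiCl, imidazole, DMAP (cat.), DMF, 0 → 23 °C
Reagents that add atoms: chlorotriethylsilane, CC[Si](Cl)(CC)CC
Why: Silyl ether formation caps the C8 hydroxyl so that it can neither translactonise nor interfere with the metathesis and enolate steps, and the silyl chloride (not a triflate) spares the epoxide; no centre changes (the C4 label becomes R only through the Si priority).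

Step 9
Reactants: 16 (4R,5S)-5-[(2S,3R)-3-(but-3-en-1-yl)-3-methyloxiran-2-yl]-4-{(1R)-3-methyl-1-[(triethylsilyl)oxy]but-3-en-1-yl}oxolan-2-one
Product: 17 (1(10)Z,4R,5S,6S,7R,8R)-4,5-epoxy-8-[(triethylsilyl)oxy]-13-norgermacr-1(10)-en-12,6-olide
Conditions: second-generation Grubbs catalyst RuCl2(PCy3)(H2IMes)(=CHPh) (10 mol %), toluene (1 mM), 80 °C
Reagents that add atoms: none
Why: Ring-closing metathesis between the monosubstituted and the 1,1-disubstituted alkene closes the ten-membered ring, with the cis-lactone and cis-epoxide as turn elements, and ring strain enforces the (Z)-trisubstituted C1=C10 alkene because the (E)-isomer is far more strained in a cyclodecene.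

Step 10
Reactants: 17 (1(10)Z,4R,5S,6S,7R,8R)-4,5-epoxy-8-[(triethylsilyl)oxy]-13-norgermacr-1(10)-en-12,6-olide
Product: 19 (1(10)Z,4R,5S,6S,7R,8R)-13-(dimethylamino)-4,5-epoxy-8-[(triethylsilyl)oxy]germacr-1(10)-en-12,6-olide, via lithium lactone enolate 18 (not isolated)
Conditions: LiN(iPr)2, THF, −78 °C; then CH2=NMe2+ I−, −78 → 0 °C
Reagents that add atoms: N,N-dimethylmethyleneiminium iodide (Eschenmoser's salt), C=[N+](C)C.[I-]
Why: Kinetic deprotonation of the only acidic position (lactone α-CH2) and Mannich alkylation of the enolate installs C13, and the new C11 centre is removed in the next step so its configuration does not matter.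

Step 11
Reactants: 19 (1(10)Z,4R,5S,6S,7R,8R)-13-(dimethylamino)-4,5-epoxy-8-[(triethylsilyl)oxy]germacr-1(10)-en-12,6-olide
Product: 21 (1(10)Z,4R,5S,6S,7R,8R)-4,5-epoxy-8-[(triethylsilyl)oxy]germacra-1(10),11(13)-dien-12,6-olide, via trimethylammonium iodide 20 (not isolated)
Conditions: MeI, MeOH, 23 °C; then aq. NaHCO3, EtOAc, 23 °C
Reagents that add atoms: none
Why: N-Methylation turns the amine into a leaving group and mild base triggers Hofmann-type β-elimination at the acidic α-hydrogen, giving the exocyclic α-methylene lactone without touching C7.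

Step 12
Reactants: 21 (1(10)Z,4R,5S,6S,7R,8R)-4,5-epoxy-8-[(triethylsilyl)oxy]germacra-1(10),11(13)-dien-12,6-olide
Product: 22 (1(10)Z,4R,5S,6S,7S,8R)-4,5-epoxy-8-hydroxygermacra-1(10),11(13)-dien-12,6-olide
Conditions: HF·pyridine, pyridine, THF, 0 °C
Reagents that add atoms: none
Why: Buffered fluoride-mediated desilylation cleaves the secondary triethylsilyl ether under conditions too mild to open the epoxide or add to the methylene lactone.

Step 13
Reactants: 23 glycolaldehyde (used as its crystalline dimer) + 24 ethyl 2-(triphenyl-λ5-phosphanylidene)propanoate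
Product: 25 ethyl (2E)-4-hydroxy-2-methylbut-2-enoate
Conditions: CH2Cl2, 40 °C
Reagents that add atoms: none
Why: Wittig olefination with a stabilised ylide gives the (E)-trisubstituted enoate, which defines the side-chain geometry.

Step 14
Reactants: 25 ethyl (2E)-4-hydroxy-2-methylbut-2-enoate
Product: 27 (2E)-4-hydroxy-2-methylbut-2-enoic acid, via lithium carboxylate 26 (not isolated)
Conditions: LiOH, THF/H2O, 0 → 23 °C; then 1 M HCl
Reagents that add atoms: lithium hydroxide, [Li+].[OH-]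
Why: Saponification of the ethyl ester and acidification give the acid, and the (E)-geometry prevents cyclisation to a butenolide.

Step 15
Reactants: 27 (2E)-4-hydroxy-2-methylbut-2-enoic acid
Product: 29 (2E)-4-(acetyloxy)-2-methylbut-2-enoic acid, via mixed acetic anhydride 28 (not isolated)
Conditions: Ac2O, pyridine, DMAP (cat.), CH2Cl2, 0 → 23 °C; then H2O, THF
Reagents that add atoms: acetic anhydride, CC(=O)OC(C)=O
Why: DMAP-catalysed acetylation protects the primary alcohol as an ester that an enzyme can remove later, and the transient mixed anhydride at the carboxyl group is hydrolysed selectively by water.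

Step 16
Reactants: 22 (1(10)Z,4R,5S,6S,7S,8R)-4,5-epoxy-8-hydroxygermacra-1(10),11(13)-dien-12,6-olide + 29 (2E)-4-(acetyloxy)-2-methylbut-2-enoic acid
Product: 31 (1(10)Z,4R,5S,6S,7S,8R)-8-{[(2E)-4-(acetyloxy)-2-methylbut-2-enoyl]oxy}-4,5-epoxygermacra-1(10),11(13)-dien-12,6-olide, via Yamaguchi mixed anhydride 30 (not isolated)
Conditions: 2,4,6-Cl3C6H2COCl, Et3N, toluene, 23 °C; then 22, DMAP, toluene, 23 °C
Reagents that add atoms: none
Why: Yamaguchi esterification (DMAP-activated mixed anhydride) acylates the hindered secondary C8 alcohol with retention and faster than translactonisation, and the (E)-α-methyl enoate does not isomerise.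

Step 17
Reactants: 31 (1(10)Z,4R,5S,6S,7S,8R)-8-{[(2E)-4-(acetyloxy)-2-methylbut-2-enoyl]oxy}-4,5-epoxygermacra-1(10),11(13)-dien-12,6-olide
Product: 32 (1(10)Z,4R,5S,6S,7S,8R)-4,5-epoxy-8-{[(2E)-4-hydroxy-2-methylbut-2-enoyl]oxy}germacra-1(10),11(13)-dien-12,6-olide
Conditions: immobilised Candida antarctica lipase B (a lipase), n-BuOH, t-BuOMe, 30 °C
Reagents that add atoms: none
Why: The lipase (a serine hydrolase) transesterifies only the unhindered primary acetate to butanol under neutral anhydrous conditions, whereas the α-branched enoate at C8, the γ-lactone, the methylene Michael acceptor and the epoxide are not substrates, so the target is released without chemical acid or base.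

**Compound list**
1 | hex-1-en-5-yne | C=CCCC#C | starting material
2 | lithium hex-5-en-1-yn-1-ide | [Li]C#CCCC=C | intermediate
3 | methyl hept-6-en-2-ynoate | C=CCCC#CC(=O)OC | intermediate
4 | lithium [(1E)-1-(methoxycarbonyl)-2-methylhexa-1,5-dien-1-yl](methyl)cuprate | C=CCC/C(C)=C(/[Cu-]C)C(=O)OC.[Li+] | intermediate
5 | methyl (2Z)-3-methylhepta-2,6-dienoate | C=CCC/C(C)=C\C(=O)OC | intermediate
6 | (2Z)-3-methylhepta-2,6-dienal | C=CCC/C(C)=C\C=O | intermediate
7 | (2Z)-3-methylhepta-2,6-dien-1-ol | C=CCC/C(C)=C\CO | intermediate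
8 | [(2S,3R)-3-(but-3-en-1-yl)-3-methyloxiran-2-yl]methanol | C=CCC[C@@]1(C)O[C@H]1CO | intermediate
9 | (2R,3R)-3-(but-3-en-1-yl)-3-methyloxirane-2-carbaldehyde | C=CCC[C@@]1(C)O[C@H]1C=O | intermediate
10 | methyl 4-oxobutanoate | COC(=O)CCC=O | starting material
11 | methyl (3R,4S)-4-[(2S,3R)-3-(but-3-en-1-yl)-3-methyloxiran-2-yl]-3-formyl-4-hydroxybutanoate | COC(=O)C[C@@H](C=O)[C@H](O)[C@@H]1O[C@]1(C)CCC=C | intermediate
12 | (2S,3R)-2-[(2S,3R)-3-(but-3-en-1-yl)-3-methyloxiran-2-yl]-5-oxooxolane-3-carbaldehyde | C1C(=O)O[C@H]([C@@H]2O[C@]2(C)CCC=C)[C@@H]1C=O | intermediate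
13 | 4,4,5,5-tetramethyl-2-(2-methylprop-2-en-1-yl)-1,3,2-dioxaborolane | CC(=C)CB1OC(C)(C)C(C)(C)O1 | starting material
14 | (4S,5S)-5-[(2S,3R)-3-(but-3-en-1-yl)-3-methyloxiran-2-yl]-4-{(1R)-3-methyl-1-[(4,4,5,5-tetramethyl-1,3,2-dioxaborolan-2-yl)oxy]but-3-en-1-yl}oxolan-2-one | C1C(=O)O[C@H]([C@@H]2O[C@]2(C)CCC=C)[C@@H]1[C@H](OB1OC(C)(C)C(C)(C)O1)CC(C)=C | intermediate
15 | (4S,5S)-5-[(2S,3R)-3-(but-3-en-1-yl)-3-methyloxiran-2-yl]-4-[(1R)-1-hydroxy-3-methylbut-3-en-1-yl]oxolan-2-one | C1C(=O)O[C@H]([C@@H]2O[C@]2(C)CCC=C)[C@@H]1[C@H](O)CC(C)=C | intermediate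
16 | (4R,5S)-5-[(2S,3R)-3-(but-3-en-1-yl)-3-methyloxiran-2-yl]-4-{(1R)-3-methyl-1-[(triethylsilyl)oxy]but-3-en-1-yl}oxolan-2-one | C1C(=O)O[C@H]([C@@H]2O[C@]2(C)CCC=C)[C@@H]1[C@H](O[Si](CC)(CC)CC)CC(C)=C | intermediate
17 | (1(10)Z,4R,5S,6S,7R,8R)-4,5-epoxy-8-[(triethylsilyl)oxy]-13-norgermacr-1(10)-en-12,6-olide | C1C(=O)O[C@H]2[C@@H]1[C@H](O[Si](CC)(CC)CC)C/C(C)=C\CC[C@@]1(C)O[C@@H]21 | intermediate
18 | lithium enolate of 17 (O-lithio ketene acetal, C11=C12) | C1=C(O[Li])O[C@H]2[C@@H]1[C@H](O[Si](CC)(CC)CC)C/C(C)=C\CC[C@@]1(C)O[C@@H]21 | intermediate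
19 | (1(10)Z,4R,5S,6S,7R,8R)-13-(dimethylamino)-4,5-epoxy-8-[(triethylsilyl)oxy]germacr-1(10)-en-12,6-olide (C11 epimers) | CN(C)CC1C(=O)O[C@H]2[C@@H]1[C@H](O[Si](CC)(CC)CC)C/C(C)=C\CC[C@@]1(C)O[C@@H]21 | intermediate
20 | N-methyl quaternary ammonium iodide of 19 | C[N+](C)(C)CC1C(=O)O[C@H]2[C@@H]1[C@H](O[Si](CC)(CC)CC)C/C(C)=C\CC[C@@]1(C)O[C@@H]21.[I-] | intermediate
21 | (1(10)Z,4R,5S,6S,7R,8R)-4,5-epoxy-8-[(triethylsilyl)oxy]germacra-1(10),11(13)-dien-12,6-olide | C=C1C(=O)O[C@H]2[C@@H]1[C@H](O[Si](CC)(CC)CC)C/C(C)=C\CC[C@@]1(C)O[C@@H]21 | intermediate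
22 | (1(10)Z,4R,5S,6S,7S,8R)-4,5-epoxy-8-hydroxygermacra-1(10),11(13)-dien-12,6-olide | C=C1C(=O)O[C@H]2[C@@H]1[C@H](O)C/C(C)=C\CC[C@@]1(C)O[C@@H]21 | intermediate
23 | glycolaldehyde (2-hydroxyacetaldehyde, supplied as its dimer) | OCC=O | starting material
24 | ethyl 2-(triphenyl-λ5-phosphanylidene)propanoate | CCOC(=O)C(C)=P(c1ccccc1)(c1ccccc1)c1ccccc1 | starting material
25 | ethyl (2E)-4-hydroxy-2-methylbut-2-enoate | CCOC(=O)/C(C)=C/CO | intermediate
26 | lithium (2E)-4-hydroxy-2-methylbut-2-enoate | [Li+].[O-]C(=O)/C(C)=C/CO | intermediate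
27 | (2E)-4-hydroxy-2-methylbut-2-enoic acid | OC(=O)/C(C)=C/CO | intermediate
28 | acetic (2E)-4-(acetyloxy)-2-methylbut-2-enoic anhydride | CC(=O)OC(=O)/C(C)=C/COC(C)=O | intermediate
29 | (2E)-4-(acetyloxy)-2-methylbut-2-enoic acid | OC(=O)/C(C)=C/COC(C)=O | intermediate
30 | (2E)-4-(acetyloxy)-2-methylbut-2-enoic 2,4,6-trichlorobenzoic anhydride | O=C(OC(=O)/C(C)=C/COC(C)=O)c1c(Cl)cc(Cl)cc1Cl | intermediate
31 | (1(10)Z,4R,5S,6S,7S,8R)-8-{[(2E)-4-(acetyloxy)-2-methylbut-2-enoyl]oxy}-4,5-epoxygermacra-1(10),11(13)-dien-12,6-olide | C=C1C(=O)O[C@H]2[C@@H]1[C@H](OC(=O)/C(C)=C/COC(C)=O)C/C(C)=C\CC[C@@]1(C)O[C@@H]21 | intermediate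
32 | (1(10)Z,4R,5S,6S,7S,8R)-4,5-epoxy-8-{[(2E)-4-hydroxy-2-methylbut-2-enoyl]oxy}germacra-1(10),11(13)-dien-12,6-olide | C=C1C(=O)O[C@H]2[C@@H]1[C@H](OC(=O)/C(C)=C/CO)C/C(C)=C\CC[C@@]1(C)O[C@@H]21 | target

**Step count and risk**
Total step count: 17. Longest linear sequence: 14 steps (steps 1–12, 16, 17); steps 13–15 make the side-chain acid.

Steps most likely to fail:

Step 6 (cross-aldol and lactonisation). The epoxy aldehyde is an unusual acceptor, donor self-aldol competes, and the acid used for lactonisation must not open the epoxide or epimerise C7. The fallback sets out from 9 and comes back at 21, replacing the enamine aldol by a Barbier allylation that forms the methylene lactone directly. [(4-Methoxyphenyl)methoxy]acetaldehyde and methyl acrylate give, with DABCO, the Morita–Baylis–Hillman adduct methyl 3-hydroxy-4-[(4-methoxyphenyl)methoxy]-2-methylidenebutanoate F1. N-Bromosuccinimide/Me2S converts it by SN2′ bromination into methyl (2Z)-2-(bromomethyl)-4-[(4-methoxyphenyl)methoxy]but-2-enoate F2. Indium-mediated allylation–lactonisation of 9 with F2 in THF/H2O (chair transition state of the Z-type allylindium on the Felkin–Anh face) gives the cis α-methylene lactone (4S,5S)-5-[(2S,3R)-3-(but-3-en-1-yl)-3-methyloxiran-2-yl]-4-{[(4-methoxyphenyl)methoxy]methyl}-3-methylideneoxolan-2-one F3. DDQ frees the primary alcohol (4S,5S)-5-[(2S,3R)-3-(but-3-en-1-yl)-3-methyloxiran-2-yl]-4-(hydroxymethyl)-3-methylideneoxolan-2-one F4, and Dess–Martin periodinane gives (2S,3R)-2-[(2S,3R)-3-(but-3-en-1-yl)-3-methyloxiran-2-yl]-4-methylidene-5-oxooxolane-3-carbaldehyde F5, used at once. Methallylboration with 13 as in step 7 gives (4S,5S)-5-[(2S,3R)-3-(but-3-en-1-yl)-3-methyloxiran-2-yl]-4-[(1R)-1-hydroxy-3-methylbut-3-en-1-yl]-3-methylideneoxolan-2-one F6, and Et3SiCl/imidazole gives (4R,5S)-5-[(2S,3R)-3-(but-3-en-1-yl)-3-methyloxiran-2-yl]-4-{(1R)-3-methyl-1-[(triethylsilyl)oxy]but-3-en-1-yl}-3-methylideneoxolan-2-one F7. Ring-closing metathesis as in step 9 then leads to 21, and steps 10 and 11 are not needed.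

Step 7 (methallylation). The diastereoselectivity at C8 rests on catalyst and Felkin–Anh control working together, and the aldehyde can epimerise. The fallback sets out from 12 and comes back at 15, replacing the stereoselective C–C bond formation by an enzyme-controlled reduction. Unselective Barbier methallylation of 12 (3-bromo-2-methylprop-1-ene, indium powder, THF/H2O) gives the carbinol epimers (4S,5S)-5-[(2S,3R)-3-(but-3-en-1-yl)-3-methyloxiran-2-yl]-4-(1-hydroxy-3-methylbut-3-en-1-yl)oxolan-2-one F8. Dess–Martin oxidation gives the ketone (4R,5S)-5-[(2S,3R)-3-(but-3-en-1-yl)-3-methyloxiran-2-yl]-4-(3-methylbut-3-enoyl)oxolan-2-one F9. An (R)-selective ketoreductase (NADP+, glucose, glucose dehydrogenase, pH 7 buffer with DMSO) reduces F9 under enzyme control to 15.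

Step 9 (ring-closing metathesis). Closure onto a 1,1-disubstituted alkene in a ten-membered ring can stall or give dimers. The fallback sets out from 16 and comes back at 17, replacing metathesis by carbonyl coupling and a stereospecific olefination. Ozonolysis of 16 (O3, CH2Cl2, −78 °C; PPh3) gives the keto aldehyde (4R,5S)-5-[(2S,3R)-3-methyl-3-(3-oxopropyl)oxiran-2-yl]-4-{(1R)-3-oxo-1-[(triethylsilyl)oxy]butyl}oxolan-2-one F10. SmI2-mediated intramolecular pinacol coupling at high dilution gives the cis-1,10-diol (4R,5S,6S,7R,8R)-4,5-epoxy-1,10-dihydroxy-8-[(triethylsilyl)oxy]-13-norgermacran-12,6-olide F11. Thiocarbonyldiimidazole gives the cyclic 1,10-thionocarbonate of that diol F12. Corey–Winter olefination with 1,3-dimethyl-2-phenyl-1,3,2-diazaphospholidine (stereospecific syn-elimination, cis-diol to Z-alkene) gives 17.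

**Further compounds**
F1 | step 6 | methyl 3-hydroxy-4-[(4-methoxyphenyl)methoxy]-2-methylidenebutanoate (racemic) | COC(=O)C(=C)C(O)COCc1ccc(OC)cc1
F2 | step 6 | methyl (2Z)-2-(bromomethyl)-4-[(4-methoxyphenyl)methoxy]but-2-enoate | COC(=O)/C(CBr)=C/COCc1ccc(OC)cc1
F3 | step 6 | (4S,5S)-5-[(2S,3R)-3-(but-3-en-1-yl)-3-methyloxiran-2-yl]-4-{[(4-methoxyphenyl)methoxy]methyl}-3-methylideneoxolan-2-one | C=C1C(=O)O[C@H]([C@@H]2O[C@]2(C)CCC=C)[C@@H]1COCc1ccc(OC)cc1
F4 | step 6 | (4S,5S)-5-[(2S,3R)-3-(but-3-en-1-yl)-3-methyloxiran-2-yl]-4-(hydroxymethyl)-3-methylideneoxolan-2-one | C=C1C(=O)O[C@H]([C@@H]2O[C@]2(C)CCC=C)[C@@H]1CO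
F5 | step 6 | (2S,3R)-2-[(2S,3R)-3-(but-3-en-1-yl)-3-methyloxiran-2-yl]-4-methylidene-5-oxooxolane-3-carbaldehyde | C=C1C(=O)O[C@H]([C@@H]2O[C@]2(C)CCC=C)[C@@H]1C=O
F6 | step 6 | (4S,5S)-5-[(2S,3R)-3-(but-3-en-1-yl)-3-methyloxiran-2-yl]-4-[(1R)-1-hydroxy-3-methylbut-3-en-1-yl]-3-methylideneoxolan-2-one | C=C1C(=O)O[C@H]([C@@H]2O[C@]2(C)CCC=C)[C@@H]1[C@H](O)CC(C)=C
F7 | step 6 | (4R,5S)-5-[(2S,3R)-3-(but-3-en-1-yl)-3-methyloxiran-2-yl]-4-{(1R)-3-methyl-1-[(triethylsilyl)oxy]but-3-en-1-yl}-3-methylideneoxolan-2-one | C=C1C(=O)O[C@H]([C@@H]2O[C@]2(C)CCC=C)[C@@H]1[C@H](O[Si](CC)(CC)CC)CC(C)=C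
F8 | step 7 | (4S,5S)-5-[(2S,3R)-3-(but-3-en-1-yl)-3-methyloxiran-2-yl]-4-(1-hydroxy-3-methylbut-3-en-1-yl)oxolan-2-one (carbinol epimers) | C1C(=O)O[C@H]([C@@H]2O[C@]2(C)CCC=C)[C@@H]1C(O)CC(C)=C
F9 | step 7 | (4R,5S)-5-[(2S,3R)-3-(but-3-en-1-yl)-3-methyloxiran-2-yl]-4-(3-methylbut-3-enoyl)oxolan-2-one | C1C(=O)O[C@H]([C@@H]2O[C@]2(C)CCC=C)[C@@H]1C(=O)CC(C)=C
F10 | step 9 | (4R,5S)-5-[(2S,3R)-3-methyl-3-(3-oxopropyl)oxiran-2-yl]-4-{(1R)-3-oxo-1-[(triethylsilyl)oxy]butyl}oxolan-2-one | C1C(=O)O[C@H]([C@@H]2O[C@]2(C)CCC=O)[C@@H]1[C@H](O[Si](CC)(CC)CC)CC(C)=O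
F11 | step 9 | (4R,5S,6S,7R,8R)-4,5-epoxy-1,10-dihydroxy-8-[(triethylsilyl)oxy]-13-norgermacran-12,6-olide (1,10-cis-diol, sense at C1 and C10 not assigned) | C1C(=O)O[C@H]2[C@@H]1[C@H](O[Si](CC)(CC)CC)CC(C)(O)C(O)CC[C@@]1(C)O[C@@H]21
F12 | step 9 | cyclic 1,10-thionocarbonate of the cis-diol F11 | C1C(=O)O[C@H]2[C@@H]1[C@H](O[Si](CC)(CC)CC)CC3(C)OC(=S)OC3CC[C@@]1(C)O[C@@H]21
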